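**Plan**

1. Drimane numbers are used throughout (ring A: C1–C5 and C10; ring B: C5–C10; C11 on C9, C12 on C8, C13 and C14 on C4, C15 on C10); the target as drawn is (3S,5S,9R,10S).
2. The retrosynthesis first cuts the C11–O aryl ether (umbelliferone), then C5–C6 and C6–C7. The ring B ketone carbon C6 lies between C5 and C7, so ring B is carbon monoxide plus a ring A cyclopropane (C5, C9, C10) whose C9 bears C11 and the isopropenyl unit C8(C12)=C7.
3. The cyclopropane bonds C5–C9 and C9–C10 are cut next, back to a diazoacetoacetate held through its ester on the C3 oxygen of 2,2,4-trimethylcyclohex-3-enol, which comes from 4-methylanisole.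
4. Forward: ring A (Birch reduction, gem-dimethylation, CBS reduction), then the temporary lactone and the cyclopropane in one step, then isopropenyl group, lactone reduction and silylation, then ring B by carbonylative [5+1] ring expansion, then desilylation and the coumarin ether last.
5. Stereochemistry: C3 from the CBS reduction; C10 from carbene delivery on the face of the C3 oxygen; C5 by base equilibration to the trans ring fusion; C9 by axial protonation of the ring B dienolate anti to the C10 methyl.

Key step: step 10

Remark: in step 10 Fe(CO)5 is taken as a carrier that is regenerated under the CO atmosphere, so carbon monoxide 16 counts as the donor of C6.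

**Route**

Step 1
Reactants: 1 4-methylanisole
Product: 3 4-methylcyclohex-3-en-1-one, via 1-methoxy-4-methylcyclohexa-1,4-diene 2 (not isolated)
Conditions: Li, NH3 (l), tBuOH, THF, −78 °C; then (CO2H)2, MeOH–H2O, 20 °C
Reagents that add atoms: water, O
Why: Birch reduction of the anisole gives the 2,5-dihydro enol ether, and its mild acid hydrolysis (enol ether hydrolysis) should release the β,γ-unsaturated ketone without moving the alkene into conjugation.

Step 2
Reactants: 3 4-methylcyclohex-3-en-1-one
Product: 5 2,2,4-trimethylcyclohex-3-en-1-one, via 2,4-dimethylcyclohex-3-en-1-one 4 (not isolated)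
Conditions: KOtBu (2.2 equiv), MeI (2.5 equiv), tBuOH–THF, 0 → 20 °C
Reagents that add atoms: iodomethane, CI
Why: Enolate alkylation, in which C2 is both α to the ketone and allylic, so the extended dienolate forms there and should take methyl at its α-carbon twice (deconjugative α,α-dimethylation of a cyclohexenone dienolate) while the C3=C4 alkene stays in place and the transient stereocentre of 4 disappears.

Step 3
Reactants: 5 2,2,4-trimethylcyclohex-3-en-1-one
Product: 6 (1S)-2,2,4-trimethylcyclohex-3-en-1-ol
Conditions: (R)-2-methyl-CBS-oxazaborolidine (10 mol %), BH3·SMe2, THF, −20 °C; aqueous work-up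
Reagents that add atoms: none
Why: CBS reduction, in which the quaternary C2 acts as the large and C6H2 as the small ketone substituent, so the (R)-oxazaborolidine should deliver hydride to give the (S)-carbinol, the future C3 and the only stereocentre set by a reagent, while borane at −20 °C should not hydroborate the trisubstituted alkene at a competing rate.

Step 4
Reactants: 6 (1S)-2,2,4-trimethylcyclohex-3-en-1-ol; 7 2,2,6-trimethyl-4H-1,3-dioxin-4-one
Product: 9 acetoacetate ester of 6, via acetylketene 8 (not isolated)
Conditions: xylene, 140 °C (acetone distilled off)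
Reagents that add atoms: none
Why: Thermal retro-hetero-Diels–Alder cleavage of the dioxinone releases acetylketene, which acylates even a hindered secondary alcohol under neutral conditions (acetoacetylation), so the carbinol centre keeps its configuration.

Step 5
Reactants: 9 acetoacetate ester
Product: 10 2-diazoacetoacetate ester
Conditions: p-ABSA, Et3N, MeCN, 0 → 20 °C
Reagents that add atoms: 4-acetamidobenzenesulfonyl azide, CC(=O)Nc1ccc(cc1)S(=O)(=O)N=[N+]=[N-]
Why: Regitz diazo transfer onto the doubly activated methylene of the β-keto ester should give the stabilised 2-diazo-1,3-dicarbonyl compound under mild base.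

Step 6
Reactants: 10 2-diazoacetoacetate ester
Product: 11 tricyclic acetyl lactone
Conditions: Cu(acac)2 (5 mol %), PhMe, 110 °C, slow addition of 10
Reagents that add atoms: none
Why: Copper-carbenoid intramolecular cyclopropanation, in which the two-atom ester tether lets the carbene carbon (C9) reach C5=C10 only on the face of the C3 oxygen, so the six-membered lactone and the cyclopropane close together and C5, C9 and C10 are set relative to C3 (lactone carbonyl endo, acetyl exo, C10 methyl anti to the C3 oxygen), copper carbenoids favouring alkene addition over C–H insertion.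

Step 7
Reactants: 11 tricyclic acetyl lactone
Product: 12 isopropenyl lactone
Conditions: Ph3PCH3Br, KOtBu, PhMe–THF, 0 → 50 °C
Reagents that add atoms: methyltriphenylphosphonium bromide, C[P+](c1ccccc1)(c1ccccc1)c1ccccc1.[Br-]
Why: Wittig methylenation of the exo methyl ketone, the only ketone present, should give the isopropenyl group (C7) while the non-stabilised ylide leaves the hindered bridged lactone alone and the quaternary C9 cannot epimerise.

Step 8
Reactants: 12 isopropenyl lactone
Product: 13 vinylcyclopropane diol
Conditions: LiAlH4, THF, 0 → 20 °C; H2O, aq. NaOH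
Reagents that add atoms: none
Why: Hydride reduction of the lactone cleaves only the acyl C11–O bond, so C3 keeps its configuration and the C11 primary and C3 secondary alcohols are freed with alkene and cyclopropane untouched, the basic work-up avoiding cyclopropylcarbinyl cation rearrangement.

Step 9
Reactants: 13 vinylcyclopropane diol
Product: 15 bis(TBS ether) of 13, via 11-O-TBS monoether 14 (not isolated)
Conditions: TBSOTf (2.5 equiv), 2,6-lutidine, CH2Cl2, −78 → 0 °C
Reagents that add atoms: tert-butyldimethylsilyl trifluoromethanesulfonate, CC(C)(C)[Si](C)(C)OS(=O)(=O)C(F)(F)F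
Why: Silyl ether formation with the silyl triflate, which is reactive enough for the hindered C3 alcohol beside the gem-dimethyl carbon, masks both hydroxyls so that neither can bind iron or trap an acyl–iron species in the next step.

Step 10
Reactants: 15 bis(TBS ether) vinylcyclopropane; 16 carbon monoxide
Product: 19 trans-fused 7-en-6-one bis(TBS ether), via cis-fused 8-en-6-one 17 (not isolated), via cis-fused 7-en-6-one 18 (not isolated)
Conditions: Fe(CO)5 (1.5 equiv), CO (1 atm), hν (medium-pressure Hg lamp, Pyrex), iPrOH, 20 °C; then DBU, CH2Cl2, 20 → 40 °C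
Reagents that add atoms: none
Why: Photolysis of Fe(CO)5 gives a zerovalent Fe(CO)4 fragment that binds the isopropenyl group and inserts into the neighbouring C5–C9 cyclopropane bond to form a σ-alkyl (C5) π-allyl (C9–C8–C7) ferracycle, after which CO migrates onto C5 with retention and reductive elimination joins the acyl carbon C6 to C7; this is the carbonylative [5+1] ring expansion of vinylcyclopropanes to cyclohexenones, known for 2-cyclopropylpropenes and alkenylcyclopropanes under Fe(CO)5 and light. Ring B thus closes as a six-membered ring by union of the five-carbon unit C7–C8–C9–C10–C5 with CO, driven by release of cyclopropane strain. The selectivity needed is cleavage of C5–C9 and not C9–C10, which should follow from iron taking the secondary C5 in preference to the quaternary C10; because C4 and C10 carry no hydrogen the iron alkyl cannot collapse to a diene by β-hydride elimination, and the room-temperature photochemical conditions avoid the thermal homodienyl hydrogen shift open to a vinylcyclopropane with a cis methyl group. Retention at C5 first gives the cis-fused 8-ene 17, DBU removes the doubly activated H7, and the dienolate should take its proton at C9 axially, anti to the C10 methyl, to give 18. C5, now α to the ketone, should then equilibrate to the trans ring fusion of 19, which places H5 on the face of the C3 oxygen as in the target. C3 and C10 are not touched, so the relative configuration set by the tether in step 6 is carried through.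

Step 11
Reactants: 19 trans-fused 7-en-6-one bis(TBS ether)
Product: 21 3,11-diol enone, via 3-O-TBS 11-alcohol 20 (not isolated)
Conditions: HF (48% aq.), MeCN, 20 → 40 °C
Reagents that add atoms: none
Why: Acidic fluoride desilylation should remove the primary and then the hindered secondary TBS ether without base, so the γ-hydrogen at C9, the α-hydrogen at C5 and the enone are not exposed to enolising conditions.

Step 12
Reactants: 21 3,11-diol enone; 22 umbelliferone
Product: 23 ferocaulidin
Conditions: PPh3, DIAD, THF, 0 → 20 °C
Reagents that add atoms: none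
Why: Mitsunobu etherification, in which the phenol (pKa about 8) protonates the betaine and its phenoxide displaces the oxyphosphonium group at primary C11, while the axial C3 alcohol beside the gem-dimethyl carbon is too hindered to react and the neutral conditions avoid β-elimination of the aryloxide across C9–C11; no stereocentre is involved.

**Compound list**

1 | 4-methylanisole | COc1ccc(C)cc1 | starting material
2 | 1-methoxy-4-methylcyclohexa-1,4-diene | COC1=CCC(C)=CC1 | intermediate (not isolated)
3 | 4-methylcyclohex-3-en-1-one | CC1=CCC(=O)CC1 | intermediate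
4 | 2,4-dimethylcyclohex-3-en-1-one (racemic) | CC1=CC(C)C(=O)CC1 | intermediate (not isolated)
5 | 2,2,4-trimethylcyclohex-3-en-1-one | CC1=CC(C)(C)C(=O)CC1 | intermediate
6 | (1S)-2,2,4-trimethylcyclohex-3-en-1-ol | CC1=CC(C)(C)[C@@H](O)CC1 | intermediate
7 | 2,2,6-trimethyl-4H-1,3-dioxin-4-one | CC1=CC(=O)OC(C)(C)O1 | starting material
8 | acetylketene (3-oxobut-1-en-1-one) | CC(=O)C=C=O | intermediate (not isolated)
9 | (1S)-2,2,4-trimethylcyclohex-3-en-1-yl 3-oxobutanoate | CC1=CC(C)(C)[C@@H](OC(=O)CC(C)=O)CC1 | intermediate
10 | (1S)-2,2,4-trimethylcyclohex-3-en-1-yl 2-diazo-3-oxobutanoate | CC1=CC(C)(C)[C@@H](OC(=O)C(=[N+]=[N-])C(C)=O)CC1 | intermediate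
11 | (1R,2S,5S,8R)-2-acetyl-8,9,9-trimethyl-4-oxatricyclo[3.3.1.0(2,8)]nonan-3-one (cyclopropane C5–C9–C10 on the face of the C3 oxygen, lactone carbonyl C11 endo, acetyl exo) | CC(=O)[C@]1(C(=O)O3)[C@H]2C(C)(C)[C@@H]3CC[C@@]12C | intermediate
12 | (1R,2R,5S,8R)-8,9,9-trimethyl-2-(prop-1-en-2-yl)-4-oxatricyclo[3.3.1.0(2,8)]nonan-3-one | C=C(C)[C@]1(C(=O)O3)[C@H]2C(C)(C)[C@@H]3CC[C@@]12C | intermediate
13 | (1S,3S,6R,7R)-7-(hydroxymethyl)-2,2,6-trimethyl-7-(prop-1-en-2-yl)bicyclo[4.1.0]heptan-3-ol (CH2OH endo, on the side of the ring hydroxyl) | C=C(C)[C@]1(CO)[C@H]2C(C)(C)[C@@H](O)CC[C@@]12C | intermediate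
14 | (1S,3S,6R,7R)-7-{[(tert-butyldimethylsilyl)oxy]methyl}-2,2,6-trimethyl-7-(prop-1-en-2-yl)bicyclo[4.1.0]heptan-3-ol | C=C(C)[C@]1(CO[Si](C)(C)C(C)(C)C)[C@H]2C(C)(C)[C@@H](O)CC[C@@]12C | intermediate (not isolated)
15 | tert-butyl({(1R,4S,6S,7R)-4-[(tert-butyldimethylsilyl)oxy]-1,5,5-trimethyl-7-(prop-1-en-2-yl)bicyclo[4.1.0]heptan-7-yl}methoxy)dimethylsilane (drimane 3S,5S,9R,10R; key-step precursor) | C=C(C)[C@]1(CO[Si](C)(C)C(C)(C)C)[C@H]2C(C)(C)[C@@H](O[Si](C)(C)C(C)(C)C)CC[C@@]12C | intermediate
16 | carbon monoxide | [C-]#[O+] | starting material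
17 | (4aR,7S,8aR)-7-[(tert-butyldimethylsilyl)oxy]-4-{[(tert-butyldimethylsilyl)oxy]methyl}-3,4a,8,8-tetramethyl-4a,5,6,7,8,8a-hexahydronaphthalen-1(2H)-one (cis-fused, C8=C9) | CC=1CC(=O)[C@H]2C(C)(C)[C@@H](O[Si](C)(C)C(C)(C)C)CC[C@@]2(C)C=1CO[Si](C)(C)C(C)(C)C | intermediate (not isolated)
18 | (4R,4aS,7S,8aR)-7-[(tert-butyldimethylsilyl)oxy]-4-{[(tert-butyldimethylsilyl)oxy]methyl}-3,4a,8,8-tetramethyl-4a,5,6,7,8,8a-hexahydronaphthalen-1(4H)-one (cis-fused, C7=C8) | CC1=CC(=O)[C@H]2C(C)(C)[C@@H](O[Si](C)(C)C(C)(C)C)CC[C@@]2(C)[C@@H]1CO[Si](C)(C)C(C)(C)C | intermediate (not isolated)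
19 | (4R,4aS,7S,8aS)-7-[(tert-butyldimethylsilyl)oxy]-4-{[(tert-butyldimethylsilyl)oxy]methyl}-3,4a,8,8-tetramethyl-4a,5,6,7,8,8a-hexahydronaphthalen-1(4H)-one (trans-fused; drimane 3S,5S,9R,10S; key-step product) | CC1=CC(=O)[C@@H]2C(C)(C)[C@@H](O[Si](C)(C)C(C)(C)C)CC[C@@]2(C)[C@@H]1CO[Si](C)(C)C(C)(C)C | intermediate
20 | (4R,4aS,7S,8aS)-7-[(tert-butyldimethylsilyl)oxy]-4-(hydroxymethyl)-3,4a,8,8-tetramethyl-4a,5,6,7,8,8a-hexahydronaphthalen-1(4H)-one | CC1=CC(=O)[C@@H]2C(C)(C)[C@@H](O[Si](C)(C)C(C)(C)C)CC[C@@]2(C)[C@@H]1CO | intermediate (not isolated)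
21 | (4R,4aS,7S,8aS)-7-hydroxy-4-(hydroxymethyl)-3,4a,8,8-tetramethyl-4a,5,6,7,8,8a-hexahydronaphthalen-1(4H)-one | CC1=CC(=O)[C@@H]2C(C)(C)[C@@H](O)CC[C@@]2(C)[C@@H]1CO | intermediate
22 | umbelliferone (7-hydroxy-2H-chromen-2-one) | Oc1ccc2ccc(=O)oc2c1 | starting material
23 | ferocaulidin, 7-{[(1R,4aS,6S,8aS)-6-hydroxy-2,5,5,8a-tetramethyl-4-oxo-1,4,4a,5,6,7,8,8a-octahydronaphthalen-1-yl]methoxy}-2H-chromen-2-one | CC1=CC(=O)[C@@H]2C(C)(C)[C@@H](O)CC[C@@]2(C)[C@@H]1COc1ccc2ccc(=O)oc2c1 | target

**Count and risks**

Total step count: 12. Longest linear sequence: 12 steps (1 → 23); compounds 7, 16 and 22 enter as purchased.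

Steps most likely to fail:

1. Step 10. Insertion of iron into the C5–C9 bond, which is flanked by the quaternary C4 and C10, may be slower than loss of iron from the alkene complex, so that the vinylcyclopropane is returned or slowly degraded under irradiation. In the base stage, protonation of the dienolate at C9 from the face of the C10 methyl, or incomplete equilibration at C5, would erode the stereochemistry. The fallback separates metalation from ring closure and sets out from 15. Treatment with Fe2(CO)9 in Et2O at 35 °C in the dark should give the isolable tricarbonyliron acyl η3-allyl complex F1 (iron σ-bound to the acyl carbon C6 on C5 and η3-bound to C7–C8–C9). After purification, heating F1 under CO (40 bar, benzene, 60 °C) should force reductive elimination to the cis-fused 8-en-6-one 17, where the fallback comes back to the route; DBU then carries 17 on to 19 as in step 10.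

2. Step 6. The acceptor/acceptor copper carbenoid may be consumed before it reaches the trisubstituted alkene beside the quaternary C4, which it can only do with the ester axial. Competing processes are carbene dimerisation, attack by the acetyl oxygen (dihydrofuran or ylide products) and insertion into ring C–H bonds. The fallback changes the carbene to a donor/acceptor type and sets out from 10. TBSOTf and Et3N (CH2Cl2, 0 °C) should give the enol silyl ether diazo ester F2. Rh2(OAc)4 (1 mol %, CH2Cl2, 20 °C) should then cyclopropanate intramolecularly through the more selective siloxyvinyl carbenoid, under the same facial control by the tether, to the siloxyvinyl lactone F3. TBAF buffered with AcOH (THF, 0 °C) should unveil the methyl ketone, which returns to the route at 11.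

3. Step 12. Substitution at C11, a β-branched primary carbon next to the quaternary C10, may be slow, so that the oxyphosphonium ion eliminates toward C9 (whose hydrogen is vinylogously acidic) or the C3 hydroxyl begins to react. The fallback reverses the polarity so that C11 is never an electrophile. It sets out from 21 and uses palladium-catalysed C–O coupling of the primary alcohol with commercial 7-bromocoumarin ([(allyl)PdCl]2, RockPhos, Cs2CO3, PhMe, 70 °C), which should give 23 directly. The C11–O bond of 21 is kept and no new compound is made on the way (F0).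

**Further compounds**

F1 | step 10 | tricarbonyliron acyl η3-allyl complex of 15 plus CO (ferracycle, drawn in its σ-form with iron on C6 and C7; cis at C5/C10) | O=C1[C@H]2C(C)(C)[C@@H](O[Si](C)(C)C(C)(C)C)CC[C@@]2(C)C(CO[Si](C)(C)C(C)(C)C)=C(C)C[Fe]1(=C=O)(=C=O)=C=O
F2 | step 6 | (1S)-2,2,4-trimethylcyclohex-3-en-1-yl 3-[(tert-butyldimethylsilyl)oxy]-2-diazobut-3-enoate | CC1=CC(C)(C)[C@@H](OC(=O)C(=[N+]=[N-])C(=C)O[Si](C)(C)C(C)(C)C)CC1
F3 | step 6 | (1R,2S,5S,8R)-2-{1-[(tert-butyldimethylsilyl)oxy]ethenyl}-8,9,9-trimethyl-4-oxatricyclo[3.3.1.0(2,8)]nonan-3-one | C=C(O[Si](C)(C)C(C)(C)C)[C@]1(C(=O)O3)[C@H]2C(C)(C)[C@@H]3CC[C@@]12C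
F0 | step 12 | none | none
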